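All runs come from a simulation for substances that don't exist; the scatter is artificial.

| flask | starting material | reagent | other conformer | remark | time |
|---|---|---|---|---|---|
| gamma | 47 mM | 1 equiv | 0.10 equiv | run made earlier |  |
| zeta | 47 mM | 1.5 equiv | 0.10 equiv | run made earlier |  |
| flask | 47 mM | 2.00 equiv | 0.100 equiv |  | 4.0 d |

- gamma (time / d: target / %, isomer of the product / %): 0.125: 14.8, 36.5; 0.333: 21.3, 51.3; 0.625: 23.5, 57.2; 1.04: 24.7, 60.8; 1.67: 25.7, 63.2; 2.08: 25.9, 63.9; 2.50: 25.7, 63.6
- zeta (time / d: target / %, isomer of the product / %): 0.333: 26.5, 64.0; 0.625: 28.5, 69.4; 1.04: 29.5, 70.5; 1.25: 28.6, 70.6; 1.67: 29.1, 70.8; 2.08: 29.1, 71.2; 2.50: 28.9, 70.6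

(each reading ± 0.3 percentage points)



- share of target in target plus isomer of the product at 3.0 min
- share of target in target plus isomer of the product at 2.5 h
- share of target in target plus isomer of the product at 4.0 d
- which of target and isomer of the product there is more of at 4.0 d

- Begin at the early readings. Divide target by target plus isomer of the product in the first gamma reading, at 0.125 d, and get 28.8%; do the same at 2.08 d and get 28.8%, although [reagent] has fallen between the two.
- Pool the gamma and zeta readings at 2.08 d to get 28.9%, and call this the split, the share of target in target plus isomer of the product, or selectivity.
- Apply the bench rule: one reagent serves one unit of the pool, meaning starting material and other conformer together. Define the reach as reagent charged over pool charged.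
- Test the rule on the runs. In the gamma run the reach is 0.909, and the products stand at 89.8%; in the zeta run it is 1.36, and they stand at 100%.
- Find the border at a reach of one: below it, reagent is the limiting reagent and caps the products. This flask has a reach of 1.82, above the border.
- Count half-lives from the first zeta reading, which gives 0.0981 d. Counted in that zeta half-life, 4.0 d is 40.8 half-lives and 3.0 min is 0.0212 of one, earlier than any reading.
- Commit, as my own reckoning, to the split at all three times, with isomer of the product ahead.
- The forecast gives 29% (25% to 35%), 29% (28.3% to 30%) and 29% (28.6% to 29.4%), with isomer of the product ahead, on the ground that “the two products form in parallel, at the same order in reagent”.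
- The flask gives 29.0%, 29.0% and 29.0%, with isomer of the product ahead at 71.0% against target at 29.0%.

    starting material ⇌ other conformer, settled at all times (K = 0.310)
    starting material + reagent → target (k = 8.50 × 10⁻⁴ M⁻¹ s⁻¹)
    reagent + other conformer → isomer of the product (k = 0.00670 M⁻¹ s⁻¹)

- For the forecast to be wrong, a run would have to show the share moving with time or with the reagent charge. Multiply the split by the smaller of one and the reach to get 28.9% of target for this flask. Now cut reagent to 0.500 equiv, holding the other charges: the reach becomes 0.455, below the border, so expect 13.1% of target. That neighbouring flask has reagent at 0% at 4.00 d, a share of 29.0%, target at 13.2%, and starting material at 41.6%.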